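**Plan**

- **Labels and cuts.** Labels are oxane O1 and C2–C6, and side chain C1'–C4' with Cl on C2'. The retrosynthesis cuts, in this order: C2–OH/C3–H (hydration of bromo enol ether 20); C3–Br (from C3–CO2H); O1–C2 (O1 returns to that carboxyl carbon); C3–C4 (ring closure in δ-lactone 16); C3'=C4' (Takai olefination); and C2'–CH3 and C2'–Cl (set on a γ-lactone).
- **Enabling feature.** C2 is a masked methyl ketone and C3 is its α-carbon. O1–C6 and C4 are the two CH2 arms on C5. An acetoacetate hung on the C6 oxygen therefore places a soft C3 nucleophile six ring atoms from a C4 iodide.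
- **Rings, forward.** Ring A is a temporary γ-lactone (C4–C5–C2'–C3'–O). It is opened, and ring B, a temporary δ-lactone, is closed at C3–C4. Ring C, the final oxane, then forms by moving O1 from the lactone carbonyl to C2.
- **The extra carbon.** The one extra carbon from diketene serves as tether, as activator of C3 and as placeholder for bromine. It leaves as CO2.
- **Stereochemistry.** C5 comes from an asymmetric conjugate reduction. C2' comes from methylation of the ring A enolate anti to the C5 arm. The E-alkene comes from the Takai olefination. C3 and C2 come from trans-diaxial addition of water to 20, supported by the anomeric effect.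

Key step: step 11

Assumption: in step 3 the (S)-ligand is taken to deliver hydride to the face of 5 that gives (R)-6; the antipodal ligand is used if the sense of induction is the reverse.

Step 1
Reactants: 1 1,3-dihydroxyacetone (used as its commercial dimer); 2 ethyl (triphenylphosphoranylidene)acetate
Product: 4 4-(hydroxymethyl)furan-2(5H)-one, via ethyl 4-hydroxy-3-(hydroxymethyl)but-2-enoate 3 (not isolated)
Conditions: CH2Cl2, rt, 16 h
Reagents that add atoms: none
Why: Wittig olefination of the symmetrical ketone with a stabilised ylide gives an enoate in which one CH2OH is always cis to the ester, so lactonisation to the butenolide follows in the flask and no stereocentre arises.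

Step 2
Reactants: 4 4-(hydroxymethyl)furan-2(5H)-one
Product: 5 4-({[tert-butyl(dimethyl)silyl]oxy}methyl)furan-2(5H)-one
Conditions: TBSCl, imidazole, DMF, 0 °C to rt
Reagents that add atoms: tert-butyldimethylsilyl chloride, CC(C)(C)[Si](C)(C)Cl
Why: Standard silylation of a primary alcohol; the ether keeps the two CH2O arms different, which blocks racemisation by translactonisation later on.

Step 3
Reactants: 5 4-({[tert-butyl(dimethyl)silyl]oxy}methyl)furan-2(5H)-one
Product: 6 (4R)-4-({[tert-butyl(dimethyl)silyl]oxy}methyl)oxolan-2-one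
Conditions: Cu(OAc)2·H2O (2 mol %), (S)-DTBM-SEGPHOS (2 mol %), (EtO)2MeSiH, t-BuOH, toluene, 0 °C
Reagents that add atoms: none
Why: Copper hydride asymmetric conjugate reduction of a β-substituted butenolide; the chiral bisphosphine selects one enantiotopic face and so sets the future C5.

Step 4
Reactants: 6 (4R)-4-({[tert-butyl(dimethyl)silyl]oxy}methyl)oxolan-2-one
Product: 7 (4R)-3-chloro-4-({[tert-butyl(dimethyl)silyl]oxy}methyl)oxolan-2-one (C3 epimers)
Conditions: LDA, THF, −78 °C; enolate cannulated into C2Cl6, THF, −78 °C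
Reagents that add atoms: hexachloroethane, ClC(Cl)(Cl)C(Cl)(Cl)Cl
Why: Electrophilic α-chlorination of a lactone lithium enolate; inverse addition should suppress proton exchange and dichlorination, and the new centre needs no control because step 5 flattens it again.

Step 5
Reactants: 7 (4R)-3-chloro-4-({[tert-butyl(dimethyl)silyl]oxy}methyl)oxolan-2-one
Product: 8 (3S,4R)-3-chloro-4-({[tert-butyl(dimethyl)silyl]oxy}methyl)-3-methyloxolan-2-one (CH3 trans and Cl cis to the silyloxymethyl arm)
Conditions: LiHMDS, THF–DMPU, −78 °C; MeI, −78 to −40 °C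
Reagents that add atoms: iodomethane, CI
Why: Alkylation of an α-chloro ester enolate; MeI should approach the planar five-ring enolate of ring A anti to the C4 arm, so cyclic 1,2-induction sets the tertiary chloride centre C2'.

Step 6
Reactants: 8 (3S,4R)-3-chloro-4-({[tert-butyl(dimethyl)silyl]oxy}methyl)-3-methyloxolan-2-one
Product: 9 (3S,4R)-3-chloro-4-({[tert-butyl(dimethyl)silyl]oxy}methyl)-3-methyloxolan-2-ol (anomers)
Conditions: DIBAL-H (1.1 equiv), CH2Cl2, −78 °C; Rochelle salt
Reagents that add atoms: none
Why: Partial lactone reduction stops at the aluminium hemiacetal at −78 °C, and the quaternary α-carbon cannot epimerise.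

Step 7
Reactants: 9 (3S,4R)-3-chloro-4-({[tert-butyl(dimethyl)silyl]oxy}methyl)-3-methyloxolan-2-ol
Product: 10 (2R,3S,4E)-5-bromo-2-({[tert-butyl(dimethyl)silyl]oxy}methyl)-3-chloro-3-methylpent-4-en-1-ol
Conditions: CHBr3, anhydrous CrBr2 (excess), THF, 0 °C to rt
Reagents that add atoms: bromoform, BrC(Br)Br
Why: Takai olefination of the lactol through its open hydroxy aldehyde; the geminal dichromium reagent should give the E-bromoalkene with this bulky α-quaternary aldehyde, CrBr2 avoids chloride/bromide scrambling, and ring A opens to free the C4 hydroxyl.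

Step 8
Reactants: 10 (2R,3S,4E)-5-bromo-2-({[tert-butyl(dimethyl)silyl]oxy}methyl)-3-chloro-3-methylpent-4-en-1-ol
Product: 11 tert-butyl{[(2R,3R,4E)-5-bromo-3-chloro-2-(iodomethyl)-3-methylpent-4-en-1-yl]oxy}dimethylsilane
Conditions: I2, PPh3, imidazole, CH2Cl2, 0 °C
Reagents that add atoms: iodine, II
Why: Appel iodination of the primary alcohol under buffered conditions leaves the tertiary chloride, the vinyl bromide and the silyl ether alone; the changed descriptors follow only from the rank of iodine.

Step 9
Reactants: 11 tert-butyl{[(2R,3R,4E)-5-bromo-3-chloro-2-(iodomethyl)-3-methylpent-4-en-1-yl]oxy}dimethylsilane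
Product: 12 (2R,3R,4E)-5-bromo-3-chloro-2-(iodomethyl)-3-methylpent-4-en-1-ol
Conditions: HF·pyridine, THF, 0 °C
Reagents that add atoms: none
Why: Acidic fluoride desilylation frees the C6 hydroxyl without ever forming an alkoxide, so oxetane formation with the C4 iodide is avoided.

Step 10
Reactants: 12 (2R,3R,4E)-5-bromo-3-chloro-2-(iodomethyl)-3-methylpent-4-en-1-ol; 13 diketene
Product: 14 (2R,3R,4E)-5-bromo-3-chloro-2-(iodomethyl)-3-methylpent-4-en-1-yl 3-oxobutanoate
Conditions: DMAP (5 mol %), CH2Cl2, −20 to 0 °C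
Reagents that add atoms: none
Why: DMAP-catalysed acetoacetylation by ring opening of diketene brings in C1, C2, C3 and the helper carbonyl carbon under nearly neutral conditions.

Step 11
Reactants: 14 (2R,3R,4E)-5-bromo-3-chloro-2-(iodomethyl)-3-methylpent-4-en-1-yl 3-oxobutanoate
Product: 16 (5R)-3-acetyl-5-[(2S,3E)-4-bromo-2-chlorobut-3-en-2-yl]oxan-2-one (C3 epimers and enol), via sodium enolate 15 (not isolated)
Conditions: NaH (1.05 equiv), THF, 0 °C; then dilution to 0.005 M, 45 °C
Reagents that add atoms: none
Why: NaH turns the acetoacetate of 14 (pKa about 11) into the chelated sodium enolate 15, whose C3 displaces iodide from C4 in an intramolecular SN2 reaction, so the C3–C4 bond forms inside temporary ring B, in which the helper carbonyl carbon is the sixth ring atom in place of C2. The closest known reaction type is the acetoacetic ester alkylation in its intramolecular form, that is lactone formation by C-alkylation of ω-haloalkyl β-keto esters and malonates. The single ring closes in the favoured 6-(enolexo)-exo-tet mode. The only new stereocentre, C3, is an acidic β-dicarbonyl CH that needs no control and is flattened again in step 12, while C5 and C2' stay untouched because the base is consumed by C3–H and the enolate is too weak a base for E2 at the chloride. The step needs C- over O-alkylation and ring closure over dimerisation: the ketone oxygen could only close an eight-membered ring, the ester oxygen is held with it in the sodium chelate and faces a soft iodide, and high dilution deals with dimerisation. The tertiary allylic chloride and the vinyl bromide are not SN2 partners, so the primary iodide is the only electrophile.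

Step 12
Reactants: 16 (5R)-3-acetyl-5-[(2S,3E)-4-bromo-2-chlorobut-3-en-2-yl]oxan-2-one
Product: 18 2-(trimethylsilyl)ethyl (3R)-3-[(2S,3E)-4-bromo-2-chlorobut-3-en-2-yl]-6-methyl-3,4-dihydro-2H-pyran-5-carboxylate, via ring-opened hydroxy keto ester 17 (not isolated)
Conditions: Me3SiCH2CH2OH (5 equiv), CSA (0.2 equiv), 4 Å molecular sieves, CH2Cl2, 35 °C
Reagents that add atoms: 2-(trimethylsilyl)ethanol, C[Si](C)(C)CCO
Why: Acyl-lactone rearrangement; acid-catalysed alcoholysis opens ring B to 17, whose C6 hydroxyl adds to the ketone C2 and loses water towards C3 to give the conjugated vinylogous carbonate of ring C, and the poorly ionising solvent should spare the allylic chloride.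

Step 13
Reactants: 18 2-(trimethylsilyl)ethyl (3R)-3-[(2S,3E)-4-bromo-2-chlorobut-3-en-2-yl]-6-methyl-3,4-dihydro-2H-pyran-5-carboxylate
Product: 19 (3R)-3-[(2S,3E)-4-bromo-2-chlorobut-3-en-2-yl]-6-methyl-3,4-dihydro-2H-pyran-5-carboxylic acid
Conditions: TASF (2 equiv), DMF, 0 °C; dilute HCl work-up
Reagents that add atoms: none
Why: Fluoride-induced fragmentation of a 2-(trimethylsilyl)ethyl ester frees the acid with a weakly basic fluoride source, which hydroxide saponification of this hindered vinylogous carbonate would not allow next to the tertiary chloride.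

Step 14
Reactants: 19 (3R)-3-[(2S,3E)-4-bromo-2-chlorobut-3-en-2-yl]-6-methyl-3,4-dihydro-2H-pyran-5-carboxylic acid
Product: 20 (3R)-5-bromo-3-[(2S,3E)-4-bromo-2-chlorobut-3-en-2-yl]-6-methyl-3,4-dihydro-2H-pyran
Conditions: NBS (1.0 equiv), LiOAc (0.1 equiv), MeCN, 0 °C, dark
Reagents that add atoms: N-bromosuccinimide, O=C1CCC(=O)N1Br
Why: Hunsdiecker-type halodecarboxylation of an α,β-unsaturated acid; electrophilic bromine attacks C3, the nucleophilic carbon of the push–pull alkene, ipso to the carboxyl, and loss of CO2 restores the enol ether, so bromine goes to C3 and not to C1 while the electron-poor bromovinyl group stays inert.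

Step 15
Reactants: 20 (3R)-5-bromo-3-[(2S,3E)-4-bromo-2-chlorobut-3-en-2-yl]-6-methyl-3,4-dihydro-2H-pyran
Product: 22 (2R,3S,5R)-3-bromo-5-[(2S,3E)-4-bromo-2-chlorobut-3-en-2-yl]-2-methyloxan-2-ol, via oxocarbenium ion 21 (not isolated)
Conditions: TsOH·H2O (10 mol %), THF–H2O 4:1, 0 °C
Reagents that add atoms: water, O
Why: Acid-catalysed hydration of an enol ether with rate-limiting C-protonation; with the bulky C5 group pseudo-equatorial, the proton should enter C3 along the axial, chair-forming path trans to that group, which leaves bromine equatorial (3S), and water then adds axially to 21, a position also held by the anomeric effect (2R).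

**Compound list**

1 | 1,3-dihydroxyacetone | OCC(=O)CO | starting material
2 | ethyl (triphenylphosphoranylidene)acetate | CCOC(=O)C=P(c1ccccc1)(c1ccccc1)c1ccccc1 | starting material
3 | ethyl 4-hydroxy-3-(hydroxymethyl)but-2-enoate | CCOC(=O)C=C(CO)CO | intermediate
4 | 4-(hydroxymethyl)furan-2(5H)-one | O=C1C=C(CO)CO1 | intermediate
5 | 4-({[tert-butyl(dimethyl)silyl]oxy}methyl)furan-2(5H)-one | O=C1C=C(CO[Si](C)(C)C(C)(C)C)CO1 | intermediate
6 | (4R)-4-({[tert-butyl(dimethyl)silyl]oxy}methyl)oxolan-2-one | O=C1C[C@@H](CO[Si](C)(C)C(C)(C)C)CO1 | intermediate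
7 | (4R)-3-chloro-4-({[tert-butyl(dimethyl)silyl]oxy}methyl)oxolan-2-one | O=C1C(Cl)[C@@H](CO[Si](C)(C)C(C)(C)C)CO1 | intermediate
8 | (3S,4R)-3-chloro-4-({[tert-butyl(dimethyl)silyl]oxy}methyl)-3-methyloxolan-2-one | O=C1[C@@](C)(Cl)[C@@H](CO[Si](C)(C)C(C)(C)C)CO1 | intermediate
9 | (3S,4R)-3-chloro-4-({[tert-butyl(dimethyl)silyl]oxy}methyl)-3-methyloxolan-2-ol | OC1[C@@](C)(Cl)[C@@H](CO[Si](C)(C)C(C)(C)C)CO1 | intermediate
10 | (2R,3S,4E)-5-bromo-2-({[tert-butyl(dimethyl)silyl]oxy}methyl)-3-chloro-3-methylpent-4-en-1-ol | C[C@@](Cl)(/C=C/Br)[C@H](CO)CO[Si](C)(C)C(C)(C)C | intermediate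
11 | tert-butyl{[(2R,3R,4E)-5-bromo-3-chloro-2-(iodomethyl)-3-methylpent-4-en-1-yl]oxy}dimethylsilane | C[C@@](Cl)(/C=C/Br)[C@H](CI)CO[Si](C)(C)C(C)(C)C | intermediate
12 | (2R,3R,4E)-5-bromo-3-chloro-2-(iodomethyl)-3-methylpent-4-en-1-ol | C[C@@](Cl)(/C=C/Br)[C@H](CI)CO | intermediate
13 | diketene | C=C1CC(=O)O1 | starting material
14 | (2R,3R,4E)-5-bromo-3-chloro-2-(iodomethyl)-3-methylpent-4-en-1-yl 3-oxobutanoate | C[C@@](Cl)(/C=C/Br)[C@H](CI)COC(=O)CC(C)=O | intermediate
15 | sodium enolate of 14 | C[C@@](Cl)(/C=C/Br)[C@H](CI)COC(=O)C=C(C)[O-].[Na+] | intermediate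
16 | (5R)-3-acetyl-5-[(2S,3E)-4-bromo-2-chlorobut-3-en-2-yl]oxan-2-one | C[C@@](Cl)(/C=C/Br)[C@H]1COC(=O)C(C(C)=O)C1 | intermediate
17 | 2-(trimethylsilyl)ethyl (4R,5S,6E)-2-acetyl-7-bromo-5-chloro-4-(hydroxymethyl)-5-methylhept-6-enoate | C[C@@](Cl)(/C=C/Br)[C@H](CC(C(C)=O)C(=O)OCC[Si](C)(C)C)CO | intermediate
18 | 2-(trimethylsilyl)ethyl (3R)-3-[(2S,3E)-4-bromo-2-chlorobut-3-en-2-yl]-6-methyl-3,4-dihydro-2H-pyran-5-carboxylate | C[C@@](Cl)(/C=C/Br)[C@H]1COC(C)=C(C(=O)OCC[Si](C)(C)C)C1 | intermediate
19 | (3R)-3-[(2S,3E)-4-bromo-2-chlorobut-3-en-2-yl]-6-methyl-3,4-dihydro-2H-pyran-5-carboxylic acid | C[C@@](Cl)(/C=C/Br)[C@H]1COC(C)=C(C(=O)O)C1 | intermediate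
20 | (3R)-5-bromo-3-[(2S,3E)-4-bromo-2-chlorobut-3-en-2-yl]-6-methyl-3,4-dihydro-2H-pyran | C[C@@](Cl)(/C=C/Br)[C@H]1COC(C)=C(Br)C1 | intermediate
21 | (3S,5R)-3-bromo-5-[(2S,3E)-4-bromo-2-chlorobut-3-en-2-yl]-2-methyl-3,4,5,6-tetrahydropyrylium | C[C@@](Cl)(/C=C/Br)[C@H]1C[O+]=C(C)[C@@H](Br)C1 | intermediate
22 | (2R,3S,5R)-3-bromo-5-[(2S,3E)-4-bromo-2-chlorobut-3-en-2-yl]-2-methyloxan-2-ol | C[C@@](Cl)(/C=C/Br)[C@H]1CO[C@@](C)(O)[C@@H](Br)C1 | target

Total step count: 15. Longest linear sequence: 15 steps (1 to 22).

**Steps most likely to fail**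

**Step 11.**
- **What may go wrong:** ring closure may lose to O-alkylation through the ester oxygen, which also gives a six-membered ring, or to oligomerisation.
- **Fallback:** the order of bond formation is reversed, starting from 11.
- Diketene 13 and 2-(trimethylsilyl)ethanol (DMAP cat., CH2Cl2) give 2-(trimethylsilyl)ethyl 3-oxobutanoate F1.
- The potassium enolate of this ester (K2CO3, DMF, rt) is alkylated by iodide 11. This gives 2-(trimethylsilyl)ethyl (4R,5S,6E)-2-acetyl-7-bromo-4-({[tert-butyl(dimethyl)silyl]oxy}methyl)-5-chloro-5-methylhept-6-enoate F2.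
- HF·pyridine removes the silyl ether, and CSA over molecular sieves then cyclodehydrates through 17. The route is rejoined at 18.

**Step 12.**
- **What may go wrong:** alcoholysis of the enolised lactone may be slow, or the tertiary allylic chloride may solvolyse under acid.
- **Fallback:** ring B is kept as the final ring and the acetyl group is sacrificed instead of the lactone carbonyl, starting from 16.
- NBS (CH2Cl2, 0 °C) gives (5R)-3-acetyl-3-bromo-5-[(2S,3E)-4-bromo-2-chlorobut-3-en-2-yl]oxan-2-one F3.
- K2CO3 in MeOH at −20 °C removes the acetyl group by retro-Claisen cleavage.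
- Axial protonation of the bromo enolate should then give (3S,5R)-3-bromo-5-[(2S,3E)-4-bromo-2-chlorobut-3-en-2-yl]oxan-2-one F4.
- MeLi/CeCl3 (THF, −78 °C, AcOH quench at that temperature) adds the methyl group to the lactone carbonyl. The route comes back at 22.

**Step 15.**
- **What may go wrong:** facial selectivity in the protonation of C3 may be poor.
- **Fallback:** kinetic control is replaced by a thermodynamic relay, starting from 20.
- Any (2R,3R,5R)-3-bromo-5-[(2S,3E)-4-bromo-2-chlorobut-3-en-2-yl]-2-methyloxan-2-ol F5 formed in the hydration is separated.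
- It is equilibrated with LiBr in acetone at rt, by SN2 bromide exchange at C3 of the open-chain α-bromo ketone with inversion at each event.
- The mixture is separated again and the C3 epimer recycled. The route comes back at 22.

**Further compounds**

F1 | step 11 | 2-(trimethylsilyl)ethyl 3-oxobutanoate | CC(=O)CC(=O)OCC[Si](C)(C)C
F2 | step 11 | 2-(trimethylsilyl)ethyl (4R,5S,6E)-2-acetyl-7-bromo-4-({[tert-butyl(dimethyl)silyl]oxy}methyl)-5-chloro-5-methylhept-6-enoate | C[C@@](Cl)(/C=C/Br)[C@H](CC(C(C)=O)C(=O)OCC[Si](C)(C)C)CO[Si](C)(C)C(C)(C)C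
F3 | step 12 | (5R)-3-acetyl-3-bromo-5-[(2S,3E)-4-bromo-2-chlorobut-3-en-2-yl]oxan-2-one | C[C@@](Cl)(/C=C/Br)[C@H]1COC(=O)C(Br)(C(C)=O)C1
F4 | step 12 | (3S,5R)-3-bromo-5-[(2S,3E)-4-bromo-2-chlorobut-3-en-2-yl]oxan-2-one | C[C@@](Cl)(/C=C/Br)[C@H]1COC(=O)[C@@H](Br)C1
F5 | step 15 | (2R,3R,5R)-3-bromo-5-[(2S,3E)-4-bromo-2-chlorobut-3-en-2-yl]-2-methyloxan-2-ol | C[C@@](Cl)(/C=C/Br)[C@H]1CO[C@@](C)(O)[C@H](Br)C1
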